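Numbering used (1-benzoxepin): O1, C2 (CH–CH2Br), C3 (=CH2), C4 (CHOH), C5, C5a, C6 (CMe2), C7 (CHBr), C8, C9, C9a (C–CH3).
Retrosynthetic cuts, in order: C3=CH2/C4–OH (from the 3,4-epoxide of a 3-methyl oxepene); C2–H and C2–CH2Br (from a lactone carbonyl); O1 taken out of the C9a–C2 bond (retro-Baeyer–Villiger, oxepinone to cyclohexenone); C3=C4 (metathesis) and C2–C3 (isopropenyl addition to a C2 aldehyde); C7–Br, one C6 methyl and the C5a–allyl bond; last, C8–C9 and C5a–C9a together.
Enabling feature: in the carbocycle C5a–C6–C7–C8–C9–C9a, the quaternary C9a carries a methyl group and O1, so it can first carry an acyl carbon (C2) and gain O1 by oxygen insertion, and it lies 1,4 to the heteroatom-bearing C7. Ring A is therefore the para Diels–Alder adduct of a 2-silyloxy-3-methylbutadiene (C8, C7, C6, C5a) and methacrolein (C9, C9a, 9a-CH3, C2).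
Forward order: ring A (Diels–Alder) → enone → C5a allyl and C6 gem-dimethyl → C7 bromide → carbocyclic ring B by ring-closing metathesis → ring expansion to the oxepinone by oxygen insertion → C2 → C3/C4.
Stereochemistry: C9a from the chiral oxazaborolidinium catalyst; C5a by cuprate addition anti to the dimethoxymethyl group on C9a; C7 by equatorial hydride delivery, then SN2 inversion; C2 by hydride transfer to the cyclic oxocarbenium ion anti to the 9a-methyl; C4 by epoxidation anti to the 9a-methyl and CH2Br, kept through a syn-elimination that leaves C4–O intact.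

Key step: step 2

Assumption (chemistry): the (S)-configured oxazaborolidinium catalyst is taken to deliver the (1S)-adduct 4; should the sense of induction be the reverse, the mirror-image (R)-catalyst is used and nothing else changes.

Step 1
Reactants: 1 3-methylbut-3-en-2-one
Product: 2 3-methyl-2-[(triisopropylsilyl)oxy]buta-1,3-diene
Conditions: i-Pr3SiOTf, Et3N, Et2O, 0 °C
Reagents that add atoms: triisopropylsilyl trifluoromethanesulfonate, CC(C)[Si](C(C)C)(C(C)C)OS(=O)(=O)C(F)(F)F
Why: Soft enolization of the methyl ketone (its only enolizable site) by the silyl triflate/amine pair should give the cross-conjugated 2-silyloxydiene (silyl enol ether formation).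

Step 2
Reactants: 2 3-methyl-2-[(triisopropylsilyl)oxy]buta-1,3-diene; 3 methacrolein (2-methylprop-2-enal)
Product: 4 (1S)-1,3-dimethyl-4-[(triisopropylsilyl)oxy]cyclohex-3-ene-1-carbaldehyde
Conditions: (S)-3,3-diphenyl-1-(2-methylphenyl)tetrahydro-1H,3H-pyrrolo[1,2-c][1,3,2]oxazaborole (20 mol %), HN(SO2CF3)2 (18 mol %), CH2Cl2, −78 °C
Reagents that add atoms: none
Why: The boron of the protonated oxazaborolidine binds the formyl oxygen and lowers the LUMO of methacrolein, so that a concerted, asynchronous [4+2] cycloaddition joins the diene terminus next to the silyloxy carbon (C8, largest HOMO coefficient) to the β-carbon (C9) and the other terminus (C5a) to the α-carbon (C9a). The closest known reaction type is the chiral oxazaborolidinium-catalysed Diels–Alder reaction of 2-substituted acroleins with 2-silyloxy-1,3-dienes. Ring A (C5a, C6, C7, C8, C9, C9a) closes as a cyclohexene by a suprafacial [4+2] cycloaddition. The only new stereocenter, the quaternary C9a, is controlled by the catalyst, which shields one face of the bound s-trans enal; both diene termini are unsubstituted, so no endo/exo question arises and C5a becomes stereogenic only in step 5. The step needs para regioselectivity, secured by the C7 silyloxy donor outweighing the C6 methyl, and enantiofacial selectivity, secured by the catalyst. It also needs cycloaddition in preference to Mukaiyama-type addition, secured by the bulky triisopropylsilyl group and the low temperature.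

Step 3
Reactants: 4 (1S)-1,3-dimethyl-4-[(triisopropylsilyl)oxy]cyclohex-3-ene-1-carbaldehyde
Product: 5 (1S)-1,3-dimethyl-4-oxocyclohex-2-ene-1-carbaldehyde
Conditions: Pd(OAc)2 (1.1 equiv), MeCN, 25–40 °C
Reagents that add atoms: none
Why: Saegusa–Ito oxidation: transmetalation of the silyl enol ether to an oxa-π-allyl palladium enolate and β-hydride elimination toward the ring CH2 (C5a) should give the endocyclic conjugated enone, the non-enolizable aldehyde being inert.

Step 4
Reactants: 5 (1S)-1,3-dimethyl-4-oxocyclohex-2-ene-1-carbaldehyde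
Product: 6 (4S)-4-(dimethoxymethyl)-2,4-dimethylcyclohex-2-en-1-one
Conditions: HC(OMe)3, MeOH, p-TsOH·H2O (cat.), 25 °C
Reagents that add atoms: trimethyl orthoformate, COC(OC)OC
Why: Acid-catalysed acetalization is selective for the aldehyde over the hindered conjugated ketone and turns the formyl group into the large substituent on C9a that will steer step 5.

Step 5
Reactants: 6 (4S)-4-(dimethoxymethyl)-2,4-dimethylcyclohex-2-en-1-one
Product: 7 {[(3S,4S)-4-(dimethoxymethyl)-2,4-dimethyl-3-(prop-2-en-1-yl)cyclohex-1-en-1-yl]oxy}trimethylsilane (allyl trans to the dimethoxymethyl group)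
Conditions: CH2=CHCH2MgBr, CuBr·SMe2, Me3SiCl, THF, −78 °C
Reagents that add atoms: allylmagnesium bromide, C=CC[Mg]Br; chlorotrimethylsilane, C[Si](C)(C)Cl
Why: Silyl chloride-accelerated conjugate addition of an allylcopper reagent should place the allyl group on C5a on the face of the small 9a-methyl, anti to the bulky dimethoxymethyl group, and trap the enolate regiospecifically as its silyl enol ether.

Step 6
Reactants: 7 {[(3S,4S)-4-(dimethoxymethyl)-2,4-dimethyl-3-(prop-2-en-1-yl)cyclohex-1-en-1-yl]oxy}trimethylsilane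
Product: 9 (3R,4S)-4-(dimethoxymethyl)-2,2,4-trimethyl-3-(prop-2-en-1-yl)cyclohexan-1-one, via lithium enolate 8 (not isolated)
Conditions: MeLi, THF, 0 °C; then MeI, DMPU, −78 to 0 °C
Reagents that add atoms: iodomethane, CI
Why: Si–O cleavage by methyllithium releases the regiodefined lithium enolate, which is C-methylated at C6 to complete the gem-dimethyl group without touching C5a or C8 (regiospecific enolate alkylation).

Step 7
Reactants: 9 (3R,4S)-4-(dimethoxymethyl)-2,2,4-trimethyl-3-(prop-2-en-1-yl)cyclohexan-1-one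
Product: 10 (1R,3S,4S)-4-(dimethoxymethyl)-2,2,4-trimethyl-3-(prop-2-en-1-yl)cyclohexan-1-ol (axial hydroxyl)
Conditions: LiBH(s-Bu)3, THF, −78 °C; then H2O
Reagents that add atoms: none
Why: The bulky trialkylborohydride should attack the carbonyl next to the quaternary carbon from the equatorial direction and give the axial alcohol (substrate-controlled hydride reduction).

Step 8
Reactants: 10 (1R,3S,4S)-4-(dimethoxymethyl)-2,2,4-trimethyl-3-(prop-2-en-1-yl)cyclohexan-1-ol
Product: 11 (1S,2R,4S)-4-bromo-1-(dimethoxymethyl)-1,3,3-trimethyl-2-(prop-2-en-1-yl)cyclohexane (equatorial bromide, cis to the allyl group)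
Conditions: CBr4, PPh3, 2,6-lutidine, CH2Cl2, 0 to 25 °C
Reagents that add atoms: tetrabromomethane, BrC(Br)(Br)Br
Why: Appel reaction: bromide displaces the oxyphosphonium group with inversion (SN2), turning the axial alcohol into the equatorial bromide, while the acetal keeps the aldehyde away from a reagent pair that would dibromo-olefinate it.

Step 9
Reactants: 11 (1S,2R,4S)-4-bromo-1-(dimethoxymethyl)-1,3,3-trimethyl-2-(prop-2-en-1-yl)cyclohexane
Product: 12 (1S,2R,4S)-4-bromo-1,3,3-trimethyl-2-(prop-2-en-1-yl)cyclohexane-1-carbaldehyde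
Conditions: p-TsOH·H2O (cat.), acetone–H2O, 40 °C
Reagents that add atoms: water, O
Why: Acid-catalysed acetal hydrolysis frees the aldehyde (the future C2); the secondary bromide and the terminal alkene are inert.

Step 10
Reactants: 12 (1S,2R,4S)-4-bromo-1,3,3-trimethyl-2-(prop-2-en-1-yl)cyclohexane-1-carbaldehyde
Product: 13 1-[(1S,2R,4S)-4-bromo-1,3,3-trimethyl-2-(prop-2-en-1-yl)cyclohexyl]-2-methylprop-2-en-1-ol (both carbinol epimers)
Conditions: CH2=C(CH3)MgBr, THF, −78 to 0 °C; then H2O
Reagents that add atoms: isopropenylmagnesium bromide, C=C(C)[Mg]Br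
Why: Grignard 1,2-addition to the neopentyl aldehyde brings in C3 and its methyl; the uncontrolled carbinol center is erased in step 12.

Step 11
Reactants: 13 1-[(1S,2R,4S)-4-bromo-1,3,3-trimethyl-2-(prop-2-en-1-yl)cyclohexyl]-2-methylprop-2-en-1-ol
Product: 14 (4aR,6S,8aS)-6-bromo-2,5,5,8a-tetramethyl-1,4,4a,5,6,7,8,8a-octahydronaphthalen-1-ol (both C1 epimers, trans ring fusion)
Conditions: second-generation Grubbs catalyst RuCl2(=CHPh)(H2IMes)(PCy3) (5 mol %), CH2Cl2, 40 °C
Reagents that add atoms: none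
Why: Ring-closing metathesis between the allyl and isopropenyl groups, both equatorial on the chair of ring A, should close the trans-fused six-membered carbocycle (ring B) with loss of ethene.

Step 12
Reactants: 14 (4aR,6S,8aS)-6-bromo-2,5,5,8a-tetramethyl-1,4,4a,5,6,7,8,8a-octahydronaphthalen-1-ol
Product: 15 (4aR,6S,8aS)-6-bromo-2,5,5,8a-tetramethyl-4a,5,6,7,8,8a-hexahydronaphthalen-1(4H)-one
Conditions: Dess–Martin periodinane, NaHCO3, CH2Cl2, 25 °C
Reagents that add atoms: none
Why: Dess–Martin oxidation of the allylic alcohol converges both epimers to one enone.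

Step 13
Reactants: 15 (4aR,6S,8aS)-6-bromo-2,5,5,8a-tetramethyl-4a,5,6,7,8,8a-hexahydronaphthalen-1(4H)-one
Product: 16 (5aS,7S,9aS)-7-bromo-3,6,6,9a-tetramethyl-5a,6,7,8,9,9a-hexahydro-1-benzoxepin-2(5H)-one
Conditions: mCPBA, NaHCO3, CH2Cl2, 25 °C
Reagents that add atoms: 3-chloroperoxybenzoic acid, OOC(=O)c1cccc(Cl)c1
Why: Baeyer–Villiger oxidation: in the Criegee intermediate the tertiary C9a should migrate in preference to the alkenyl carbon, with retention, inserting O1 between C9a and C2 and expanding ring B to the oxepinone, while the electron-poor enone double bond resists the peracid.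

Step 14
Reactants: 16 (5aS,7S,9aS)-7-bromo-3,6,6,9a-tetramethyl-5a,6,7,8,9,9a-hexahydro-1-benzoxepin-2(5H)-one
Product: 18 (5aS,7S,9aS)-7-bromo-2-(bromomethyl)-3,6,6,9a-tetramethyl-2-[(trimethylsilyl)oxy]-2,5,5a,6,7,8,9,9a-octahydro-1-benzoxepine (both C2 epimers), via lithium hemiketal alkoxide 17 (not isolated)
Conditions: CH2Br2, n-BuLi (added last), THF, −78 °C; then Me3SiOTf, −78 °C
Reagents that add atoms: dibromomethane, BrCBr; trimethylsilyl trifluoromethanesulfonate, C[Si](C)(C)OS(=O)(=O)C(F)(F)F
Why: Bromomethyllithium generated in the presence of the lactone adds once to the carbonyl (halomethyllithium addition to a lactone), and silylation of the cold tetrahedral alkoxide fixes the cyclic ketal before it can ring-open or close to an oxirane.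

Step 15
Reactants: 18 (5aS,7S,9aS)-7-bromo-2-(bromomethyl)-3,6,6,9a-tetramethyl-2-[(trimethylsilyl)oxy]-2,5,5a,6,7,8,9,9a-octahydro-1-benzoxepine
Product: 19 (2R,5aS,7S,9aS)-7-bromo-2-(bromomethyl)-3,6,6,9a-tetramethyl-2,5,5a,6,7,8,9,9a-octahydro-1-benzoxepine
Conditions: Et3SiH, Me3SiOTf (cat.), CH2Cl2, −78 to −40 °C
Reagents that add atoms: none
Why: Lewis-acid ionization gives the cyclic allylic oxocarbenium ion, and the silane should transfer hydride to C2 (the oxygen-bearing terminus) from the face opposite the pseudoaxial 9a-methyl, so that H-2 is trans and CH2Br cis to that methyl (reductive deoxygenation of a ketal).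

Step 16
Reactants: 19 (2R,5aS,7S,9aS)-7-bromo-2-(bromomethyl)-3,6,6,9a-tetramethyl-2,5,5a,6,7,8,9,9a-octahydro-1-benzoxepine
Product: 20 (2R,3R,4R,5aS,7S,9aS)-7-bromo-2-(bromomethyl)-3,4-epoxy-3,6,6,9a-tetramethyldecahydro-1-benzoxepine (oxirane oxygen cis to H-2 and H-5a)
Conditions: mCPBA, NaHCO3, CH2Cl2, 0 °C
Reagents that add atoms: 3-chloroperoxybenzoic acid, OOC(=O)c1cccc(Cl)c1
Why: Peracid epoxidation of the only alkene should occur on the ring face opposite the 9a-methyl and the CH2Br group, which fixes the C4–O configuration (Prilezhaev epoxidation).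

Step 17
Reactants: 20 (2R,3R,4R,5aS,7S,9aS)-7-bromo-2-(bromomethyl)-3,4-epoxy-3,6,6,9a-tetramethyldecahydro-1-benzoxepine
Product: 21 (2R,4R,5aS,7S,9aS)-7-bromo-2-(bromomethyl)-6,6,9a-trimethyl-3-methylidenedecahydro-1-benzoxepin-4-ol (target)
Conditions: Et2Al(TMP) (made in the flask from LiTMP and Et2AlCl), toluene, 0 °C; then aq. Rochelle salt
Reagents that add atoms: none
Why: Aluminium amide-promoted epoxide-to-allylic-alcohol isomerization: aluminium binds the oxirane oxygen and the hindered amide removes a syn proton from the unhindered C3 methyl, opening the tertiary C3–O bond to the exocyclic alkene and leaving the C4–O bond, and so the C4 configuration, untouched.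

Compound list
1 | 3-methylbut-3-en-2-one | CC(=O)C(C)=C | starting material
2 | 3-methyl-2-[(triisopropylsilyl)oxy]buta-1,3-diene | C=C(C)C(=C)O[Si](C(C)C)(C(C)C)C(C)C | intermediate
3 | methacrolein (2-methylprop-2-enal) | C=C(C)C=O | starting material
4 | (1S)-1,3-dimethyl-4-[(triisopropylsilyl)oxy]cyclohex-3-ene-1-carbaldehyde | CC1=C(O[Si](C(C)C)(C(C)C)C(C)C)CC[C@](C)(C=O)C1 | intermediate
5 | (1S)-1,3-dimethyl-4-oxocyclohex-2-ene-1-carbaldehyde | O=C1CC[C@](C)(C=O)C=C1C | intermediate
6 | (4S)-4-(dimethoxymethyl)-2,4-dimethylcyclohex-2-en-1-one | O=C1CC[C@](C)(C(OC)OC)C=C1C | intermediate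
7 | {[(3S,4S)-4-(dimethoxymethyl)-2,4-dimethyl-3-(prop-2-en-1-yl)cyclohex-1-en-1-yl]oxy}trimethylsilane | C=CC[C@H]1C(C)=C(O[Si](C)(C)C)CC[C@]1(C)C(OC)OC | intermediate
8 | lithium enolate of 7 (lithium (3S,4S)-4-(dimethoxymethyl)-2,4-dimethyl-3-(prop-2-en-1-yl)cyclohex-1-en-1-olate) | C=CC[C@H]1C(C)=C([O-])CC[C@]1(C)C(OC)OC.[Li+] | intermediate
9 | (3R,4S)-4-(dimethoxymethyl)-2,2,4-trimethyl-3-(prop-2-en-1-yl)cyclohexan-1-one | C=CC[C@H]1C(C)(C)C(=O)CC[C@]1(C)C(OC)OC | intermediate
10 | (1R,3S,4S)-4-(dimethoxymethyl)-2,2,4-trimethyl-3-(prop-2-en-1-yl)cyclohexan-1-ol | C=CC[C@H]1C(C)(C)[C@H](O)CC[C@]1(C)C(OC)OC | intermediate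
11 | (1S,2R,4S)-4-bromo-1-(dimethoxymethyl)-1,3,3-trimethyl-2-(prop-2-en-1-yl)cyclohexane | C=CC[C@H]1C(C)(C)[C@@H](Br)CC[C@]1(C)C(OC)OC | intermediate
12 | (1S,2R,4S)-4-bromo-1,3,3-trimethyl-2-(prop-2-en-1-yl)cyclohexane-1-carbaldehyde | C=CC[C@H]1C(C)(C)[C@@H](Br)CC[C@]1(C)C=O | intermediate
13 | 1-[(1S,2R,4S)-4-bromo-1,3,3-trimethyl-2-(prop-2-en-1-yl)cyclohexyl]-2-methylprop-2-en-1-ol (carbinol epimers) | C=CC[C@H]1C(C)(C)[C@@H](Br)CC[C@]1(C)C(O)C(C)=C | intermediate
14 | (4aR,6S,8aS)-6-bromo-2,5,5,8a-tetramethyl-1,4,4a,5,6,7,8,8a-octahydronaphthalen-1-ol (C1 epimers) | CC1=CC[C@H]2C(C)(C)[C@@H](Br)CC[C@]2(C)C1O | intermediate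
15 | (4aR,6S,8aS)-6-bromo-2,5,5,8a-tetramethyl-4a,5,6,7,8,8a-hexahydronaphthalen-1(4H)-one | CC1=CC[C@H]2C(C)(C)[C@@H](Br)CC[C@]2(C)C1=O | intermediate
16 | (5aS,7S,9aS)-7-bromo-3,6,6,9a-tetramethyl-5a,6,7,8,9,9a-hexahydro-1-benzoxepin-2(5H)-one | CC1=CC[C@H]2C(C)(C)[C@@H](Br)CC[C@]2(C)OC1=O | intermediate
17 | lithium (5aS,7S,9aS)-7-bromo-2-(bromomethyl)-3,6,6,9a-tetramethyl-2,5,5a,6,7,8,9,9a-octahydro-1-benzoxepin-2-olate (C2 epimers) | CC1=CC[C@H]2C(C)(C)[C@@H](Br)CC[C@]2(C)OC1(CBr)[O-].[Li+] | intermediate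
18 | (5aS,7S,9aS)-7-bromo-2-(bromomethyl)-3,6,6,9a-tetramethyl-2-[(trimethylsilyl)oxy]-2,5,5a,6,7,8,9,9a-octahydro-1-benzoxepine (C2 epimers) | CC1=CC[C@H]2C(C)(C)[C@@H](Br)CC[C@]2(C)OC1(CBr)O[Si](C)(C)C | intermediate
19 | (2R,5aS,7S,9aS)-7-bromo-2-(bromomethyl)-3,6,6,9a-tetramethyl-2,5,5a,6,7,8,9,9a-octahydro-1-benzoxepine | CC1=CC[C@H]2C(C)(C)[C@@H](Br)CC[C@]2(C)O[C@H]1CBr | intermediate
20 | (2R,3R,4R,5aS,7S,9aS)-7-bromo-2-(bromomethyl)-3,4-epoxy-3,6,6,9a-tetramethyldecahydro-1-benzoxepine | C[C@@]12O[C@@H]1C[C@H]3C(C)(C)[C@@H](Br)CC[C@]3(C)O[C@H]2CBr | intermediate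
21 | (2R,4R,5aS,7S,9aS)-7-bromo-2-(bromomethyl)-6,6,9a-trimethyl-3-methylidenedecahydro-1-benzoxepin-4-ol | C=C1[C@H](O)C[C@H]2C(C)(C)[C@@H](Br)CC[C@]2(C)O[C@H]1CBr | target

Total step count: 17. Longest linear sequence: 17 steps (from 1; methacrolein 3 enters at step 2).

Steps most likely to fail

Step 5. What may go wrong: 1,2-addition of the allyl metal to the carbonyl may outrun 1,4-addition at the hindered β-carbon, and face selection between the methyl and dimethoxymethyl sides may be incomplete. Fallback, setting out from 6 and returning at 11: the allyl group is replaced by vinyl transfer followed by a one-carbon homologation. Vinylmagnesium bromide with CuI and Me3SiCl (THF, −78 °C), the best-behaved conjugate addition for hindered enones, gives the vinyl silyl enol ether F1. MeLi then MeI gives the gem-dimethyl ketone F2. LiBH(s-Bu)3 gives the axial alcohol F3, and CBr4/PPh3 the equatorial bromide F4. Hydroboration of the vinyl group with 9-BBN, then NaOH/H2O2, gives the primary alcohol F5. Dess–Martin oxidation gives the aldehyde F6, and Wittig methylenation (Ph3P=CH2, THF, 0 °C) gives 11.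

Step 8. What may go wrong: anti-elimination of the axial oxyphosphonium group with the axial hydrogen on C8, and ionization with methyl migration from C6, may outrun backside attack at the neopentyl carbon. Fallback, setting out from 10 and returning at 11: activation and displacement are separated, so that no oxyphosphonium ion is formed. The alcohol is converted with ClCH2SO2Cl and pyridine (CH2Cl2, 0 °C) into the isolable chloromethanesulfonate F7, a leaving group known to favour substitution over elimination at hindered secondary carbons. F7 is then displaced with LiBr in DMF at 25–50 °C to give 11 with inversion.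

Step 13. What may go wrong: formation of the Criegee adduct at the hindered, conjugated ketone may be slow, letting epoxidation of the enone or alkenyl migration compete. Fallback, setting out from 12 and returning at 16: the oxygen is inserted at the aldehyde stage and the seven-membered ring is closed afterwards. Baeyer–Villiger oxidation of 12 (mCPBA, NaHCO3, CH2Cl2, 0 °C; tertiary migration with retention) gives the formate F8. Methanolysis (K2CO3, MeOH) gives the tertiary alcohol F9. Acylation (KHMDS, THF, −78 °C; then methacryloyl chloride) gives the methacrylate F10. Ring-closing metathesis (second-generation Grubbs catalyst RuCl2(=CHPh)(H2IMes)(PCy3), toluene, 80 °C, high dilution) gives 16.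

Further compounds
F1 | step 5 | {[(3S,4S)-4-(dimethoxymethyl)-3-ethenyl-2,4-dimethylcyclohex-1-en-1-yl]oxy}trimethylsilane (vinyl analogue of 7) | C=C[C@H]1C(C)=C(O[Si](C)(C)C)CC[C@]1(C)C(OC)OC
F2 | step 5 | 4-(dimethoxymethyl)-3-ethenyl-2,2,4-trimethylcyclohexan-1-one (vinyl analogue of 9) | C=C[C@H]1C(C)(C)C(=O)CC[C@]1(C)C(OC)OC
F3 | step 5 | 4-(dimethoxymethyl)-3-ethenyl-2,2,4-trimethylcyclohexan-1-ol, axial hydroxyl (vinyl analogue of 10) | C=C[C@H]1C(C)(C)[C@H](O)CC[C@]1(C)C(OC)OC
F4 | step 5 | 4-bromo-1-(dimethoxymethyl)-2-ethenyl-1,3,3-trimethylcyclohexane, equatorial bromide (vinyl analogue of 11) | C=C[C@H]1C(C)(C)[C@@H](Br)CC[C@]1(C)C(OC)OC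
F5 | step 5 | 2-[3-bromo-6-(dimethoxymethyl)-2,2,6-trimethylcyclohexyl]ethan-1-ol (configuration as in 11) | OCC[C@H]1C(C)(C)[C@@H](Br)CC[C@]1(C)C(OC)OC
F6 | step 5 | 2-[3-bromo-6-(dimethoxymethyl)-2,2,6-trimethylcyclohexyl]acetaldehyde (configuration as in 11) | O=CC[C@H]1C(C)(C)[C@@H](Br)CC[C@]1(C)C(OC)OC
F7 | step 8 | (1R,3S,4S)-4-(dimethoxymethyl)-2,2,4-trimethyl-3-(prop-2-en-1-yl)cyclohexyl chloromethanesulfonate | C=CC[C@H]1C(C)(C)[C@H](OS(=O)(=O)CCl)CC[C@]1(C)C(OC)OC
F8 | step 13 | 4-bromo-1,3,3-trimethyl-2-(prop-2-en-1-yl)cyclohexyl formate (configuration as in 12, oxygen in place of the formyl carbon) | C=CC[C@H]1C(C)(C)[C@@H](Br)CC[C@]1(C)OC=O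
F9 | step 13 | 4-bromo-1,3,3-trimethyl-2-(prop-2-en-1-yl)cyclohexan-1-ol (tertiary alcohol, configuration as in F8) | C=CC[C@H]1C(C)(C)[C@@H](Br)CC[C@]1(C)O
F10 | step 13 | 4-bromo-1,3,3-trimethyl-2-(prop-2-en-1-yl)cyclohexyl 2-methylprop-2-enoate (configuration as in F8) | C=CC[C@H]1C(C)(C)[C@@H](Br)CC[C@]1(C)OC(=O)C(C)=C
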